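At the first reading, 4.8 min, the Saturday's run holds 0.01442 M of c(product), and the Friday's run, charged with half the c(partner), holds 0.00927 M. We start from that pair of numbers.

| setting | Saturday's | Sunday's | Friday's | Wednesday's | Thursday's |
|---|---|---|---|---|---|
| substrate | 0.0800 M | 0.0400 M | 0.0800 M | 0.0800 M | 0.0800 M |
| partner | 0.0880 M | 0.0480 M | 0.0440 M | 0.0880 M | 0.0880 M |
| catalyst | 4.00 × 10⁻⁴ M | 4.00 × 10⁻⁴ M | 4.00 × 10⁻⁴ M | 2.00 × 10⁻⁴ M | 4.00 × 10⁻⁴ M |
| time |  |  |  |  | 60 min |

| run | time / min | [product] / M |
|---|---|---|
| Saturday's run | 4.8 | 0.01442 |
| Saturday's run | 9.6 | 0.02644 |
| Saturday's run | 14 | 0.03693 |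
| Saturday's run | 19 | 0.04665 |
| Saturday's run | 24 | 0.05526 |
| Sunday's run | 4.8 | 0.00899 |
| Sunday's run | 9.6 | 0.01659 |
| Sunday's run | 14 | 0.02272 |
| Sunday's run | 19 | 0.02787 |
| Sunday's run | 24 | 0.03178 |
| Friday's run | 4.8 | 0.00927 |
| Friday's run | 9.6 | 0.01746 |
| Friday's run | 14 | 0.02347 |
| Friday's run | 19 | 0.02973 |
| Friday's run | 24 | 0.03357 |
| Wednesday's run | 4.8 | 0.00718 |
| Wednesday's run | 9.6 | 0.01422 |
| Wednesday's run | 14 | 0.02004 |
| Wednesday's run | 19 | 0.02624 |
| Wednesday's run | 24 | 0.03251 |

(scatter of a reading: 2 × 10⁻⁴ M)

- Overall: substrate + partner -> product, with catalyst as catalyst.
- Constant volume, constant temperature.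
- Readings of a species count what is bound in complexes too.
- "The second partner" is partner.
- An order is taken over about fifteen percent of the charge, up and down.

* how the opening rate goes with [catalyst] round the charge of the Saturday's run: the exponent of the rate at two percent of substrate gone to product
* how the opening rate goes with [partner] round the charge of the Saturday's run: the exponent of the rate at two percent of substrate gone to product
* the Sunday's run starts with 0.0400 M less of substrate and of partner than the Saturday's run, and with no product. Compared where both hold the same amount of substrate, once fifteen percent of what the Sunday's run was charged with has turned into product, is the Sunday's run faster, slower or alike (within a tenth)?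
* product in the Thursday's run at 60 min, as a share of the substrate charged
* which of these the readings show (the substrate is lost by itself / the second partner pairs with itself / nothing beyond the main steps / the catalyst dies by itself / the second partner is lost in pairs)

Those two runs share their c(substrate) and c(catalyst). The logarithm of the ratio of product over the logarithm of the ratio of partner charged gives 0.637, and this number, the partner exponent (an apparent order), is what we carry.

Our first doubt is that it rests on two readings. Their scatter puts 0.0370 on the exponent, so it stands clear of 0.5 and of 1.

The second doubt is that product at 4.8 min is an average over a falling c(partner). Taking the partner midway through that interval in each run gives 0.615, a shift inside the scatter, so we keep our number.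

The third doubt is the clock. The Wednesday's run, with half the catalyst, reads 0.02624 M at 19 min, while the Saturday's run reads 0.02644 M at 9.6 min, so the same product takes twice the time and the catalyst exponent lies near 1.

What does a fraction mean? We solve both ends. A partner that stays single enters with exponent 1, and one held in pairs enters through the root of its charge, with exponent 0.5, so joining the ends gives a value between them. But a cycle that saturates in partner also passes through such a value, so we carry the number and leave the mechanism open.

The forecast gives 1 for the catalyst (0.9 to 1.1) and 0.55 for the partner (0.42 to 0.7). It calls the Sunday's run alike, puts the Thursday's run at 98.5% (95% to 100%), and names nothing beyond the main steps. Of pairing it says: “Partner pairing fits too, but is not required.” Its partner exponent is lower than ours. Ours is taken across the span from the Friday's charge to the Saturday's, not round the Saturday's charge, and it lies inside the forecast's range.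

The flask gives 1.0 for the catalyst and 0.57 for the partner, the Sunday's run is alike, the Thursday's run reaches 98.4%, and the readings show that the second partner pairs with itself.

    catalyst + substrate ⇌ catalyst-substrate complex, settled at all times (143.0 M⁻¹)
    catalyst-substrate complex + partner → product + catalyst + by-product (435.6 M⁻¹ min⁻¹)
    2 partner ⇌ idle reagent dimer, settled at all times (89.50 M⁻¹)

At the Saturday's charge, the tying up of partner as idle reagent dimer holds the partner exponent at 0.57 against 1.0 without it, the single end of our reckoning. Now we carry our 0.637 to the Sunday's run, with the substrate exponent 0.085. From the Saturday's rate 0.0031 M min⁻¹, at an early fixed amount of product, it gives 0.00198 M min⁻¹, and the Sunday's run stands at 0.0020 M min⁻¹.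

(The runs are simulated for substances that don't exist, and the scatter is random.)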